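**Plan**

- Retrosynthesis: after removing the C2 acetate and the benzylic silyl ether, the δ-lactone is cut at C11′–C13′ (ring closure) and then at the C4–O ester bond, giving fragment 1 (a 4-hydroxy-2-oxoguaianolide) and fragment 2 (an arylacetic acid). Fragment 1 is cut at C7–C8, C5–C6 and C1–C10.
- Enabling feature: with C2 held as a ketone, C3 is the α′-carbon of the C1=C5–C2=O cyclopentenone, so a methylene on C3 (C13′) is a cross-conjugated acceptor. The ester on the neighbouring C4 oxygen holds the benzylic, ester-activated C11′–H six atoms away. One Michael event closes the δ-lactone and fixes C3 and C11′; the same carbonyl then becomes the C2 acetate.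
- Forward order: cyclopentene (metathesis of linalool), 1,3-dione, tetrasubstituted enone (Michael addition, then allyl addition with carbonyl transposition), seven-membered ring (carbonyl-ene), α-methylene γ-lactone. Fragment 2 is built on methyl 4-bromo-2-iodobenzoate. The fragments are joined by esterification, and the δ-lactone is closed last.
- Stereochemistry: C4 is bought (linalool); C10 and the side-chain benzylic centre are set by catalysis; C7 and C8 are relayed from C10 in the ene closure; C3, C11′ and C2 are relayed from C4 through the key step and the following reduction.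

Key step: step 25

Remark: guaiane numbering is used for the lactone half (C1=C5 ring-fusion alkene, C2, C3, C4 with methyl C15, C6, C7, C8 with the γ-lactone oxygen, C9, C10 with methyl C14, C11–C13 methylene lactone), and C12′(=O)–C11′H(Ar)–C13′H2 are the δ-lactone carbonyl, its aryl-bearing carbon and the CH2 on C3; (S)-linalool of high enantiomeric purity is taken as commercial, and the facial sense of the iridium catalyst in step 18 is assumed (the ligand antipode is used otherwise).

**Fragment 1**

Step 1
Reactants: 1 (S)-linalool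
Product: 2 (S)-1-methylcyclopent-2-en-1-ol
Conditions: second-generation Grubbs catalyst (0.5 mol%), CH2Cl2, 40 °C
Reagents that add atoms: none
Why: Ring-closing metathesis between the vinyl group and the trisubstituted alkene expels isobutene and does not touch the carbinol carbon, so C4 is carried over from linalool.

Step 2
Reactants: 2 (S)-1-methylcyclopent-2-en-1-ol
Product: 3 (S)-tert-butyldimethyl[(1-methylcyclopent-2-en-1-yl)oxy]silane
Conditions: TBSOTf, 2,6-lutidine, CH2Cl2, 0 °C
Reagents that add atoms: tert-butyldimethylsilyl triflate CC(C)(C)[Si](C)(C)OS(=O)(=O)C(F)(F)F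
Why: Silyl triflate with a hindered pyridine base silylates the tertiary allylic alcohol, which blocks retro-aldol racemisation of C4 once the ketone is present.

Step 3
Reactants: 3 silyl ether
Product: 4 (S)-4-(tert-butyldimethylsilyloxy)-4-methylcyclopent-2-en-1-one
Conditions: CrO3, 3,5-dimethylpyrazole, CH2Cl2, −20 °C
Reagents that add atoms: chromium trioxide O=[Cr](=O)=O
Why: Chromium trioxide–pyrazole allylic oxidation attacks the only allylic methylene (C2), the other allylic carbon (C4) being quaternary, and gives the enone.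

Step 4
Reactants: 4 enone
Product: 6 (3S,4S)-4-(tert-butyldimethylsilyloxy)-3-hydroxy-4-methylcyclopentan-1-one, via boryl ketone 5 (not isolated)
Conditions: B2pin2, CuCl (5 mol%), NaOtBu (10 mol%), Xantphos (5 mol%), MeOH, THF, rt; then NaBO3·4H2O, THF–H2O, rt
Reagents that add atoms: sodium perborate [Na+].[O-]OB=O; bis(pinacolato)diboron CC1(C)OB(OC1(C)C)B1OC(C)(C)C(C)(C)O1 (boryl group of 5 only)
Why: Copper-catalysed conjugate borylation of the enone and perborate oxidation with retention place an oxygen on C5; the new carbinol centre is of no consequence because it is oxidised in step 5.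

Step 5
Reactants: 6 β-hydroxy ketone
Product: 7 (S)-4-(tert-butyldimethylsilyloxy)-4-methylcyclopentane-1,3-dione
Conditions: Dess–Martin periodinane, NaHCO3, CH2Cl2, rt
Reagents that add atoms: none
Why: Buffered Dess–Martin oxidation converts the β-hydroxy ketone into the 1,3-dione without forming an enolate next to the silyloxy group.

Step 6
Reactants: 7 dione; 8 (E)-but-2-enal
Product: 10 (4S,6S)-6-(tert-butyldimethylsilyloxy)-2-methoxy-4,6-dimethyl-3,4,6,7-tetrahydrocyclopenta[b]pyran-5(2H)-one, via hemiacetal 9 (not isolated)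
Conditions: (R)-α,α-diphenylprolinol trimethylsilyl ether (10 mol%), PhCO2H (10 mol%), CH2Cl2, 0 °C; then MeOH, PPTS, rt
Reagents that add atoms: methanol CO
Why: Iminium-activated organocatalytic Michael addition of the acidic dione carbon (C1) to crotonaldehyde sets C10 by catalyst control (the silyloxydiphenylmethyl group shields one face of the E-iminium ion), and acetalisation should then lock the adduct as the cyclic enol ether on the carbonyl oxygen remote from the quaternary C4, as expected on steric grounds.

Step 7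
Reactants: 10 methyl acetal
Product: 12 (S)-3-[(S)-2-allyl-3-(tert-butyldimethylsilyloxy)-3-methyl-5-oxocyclopent-1-en-1-yl]butanal, via tertiary alcohol 11 (not isolated)
Conditions: allylMgBr, THF, −78 → 0 °C; then 1 M HCl, THF, rt
Reagents that add atoms: allylmagnesium bromide C=CC[Mg]Br; water O
Why: Stork–Danheiser transposition: 1,2-addition of the allyl Grignard reagent to the vinylogous ester carbonyl (C5), then acid-mediated ionisation and hydrolysis, moves the carbonyl to C2, creates the tetrasubstituted C1=C5 enone and releases the C8 aldehyde from the acetal in the same operation.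

Step 8
Reactants: 12 allyl enone aldehyde
Product: 13 (S)-3-[(S)-3-(tert-butyldimethylsilyloxy)-3-methyl-2-(3-methylbut-2-en-1-yl)-5-oxocyclopent-1-en-1-yl]butanal
Conditions: 2-methyl-2-butene (excess), second-generation Grubbs catalyst (5 mol%), CH2Cl2, 40 °C
Reagents that add atoms: 2-methyl-2-butene CC=C(C)C
Why: Olefin cross-metathesis with 2-methyl-2-butene converts the terminal allyl group into a prenyl group; the electron-poor tetrasubstituted enone alkene and the aldehyde do not react with the ruthenium carbene.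

Step 9
Reactants: 13 prenyl enone aldehyde
Product: 14 (3S,5R,6S,8S)-3-(tert-butyldimethylsilyloxy)-6-hydroxy-3,8-dimethyl-5-(prop-1-en-2-yl)-3,4,5,6,7,8-hexahydroazulen-1(2H)-one
Conditions: Me2AlCl (2.5 equiv), CH2Cl2 (high dilution), −78 → −20 °C
Reagents that add atoms: none
Why: Lewis acid-promoted intramolecular carbonyl-ene reaction (the citronellal-to-isopulegol type) forms the C7–C8 bond and the seven-membered ring with hydrogen transfer from a prenyl methyl; the chair-like transition state should place the new C8–O and C7–isopropenyl bonds trans-diequatorial and keep the C10 methyl pseudoaxial to avoid allylic strain with the C2 carbonyl, which gives C8–O trans to the C10 methyl as in the target.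

Step 10
Reactants: 14 hydroxy isopropenyl ketone
Product: 15 (3S,5R,6S,8S)-3-(tert-butyldimethylsilyloxy)-6-hydroxy-5-(3-hydroxyprop-1-en-2-yl)-3,8-dimethyl-3,4,5,6,7,8-hexahydroazulen-1(2H)-one
Conditions: SeO2 (0.3 equiv), tBuOOH, salicylic acid (cat.), CH2Cl2, rt
Reagents that add atoms: tert-butyl hydroperoxide CC(C)(C)OO (oxygen relayed by SeO2)
Why: Selenium dioxide allylic oxidation (ene reaction, then [2,3]-shift) oxidises the methyl group of the 1,1-disubstituted alkene in preference to the allylic methine, and the enone alkene is too electron-poor to react.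

Step 11
Reactants: 15 allylic diol
Product: 17 (4S,7R,8S,10S)-4-(tert-butyldimethylsilyloxy)-2-oxoguaia-1(5),11(13)-dien-12,8-olide, via lactol 16 (not isolated)
Conditions: MnO2 (activated, excess), CH2Cl2, rt
Reagents that add atoms: none
Why: MnO2 oxidises the primary allylic alcohol to the enal, which closes to the lactol with the C8 hydroxyl and is oxidised again to the α-methylene γ-lactone; the trans ring fusion is already fixed at C7 and C8.

Step 12
Reactants: 17 guaianolide enone
Product: 19 (4S,7R,8S,10S)-4-(tert-butyldimethylsilyloxy)-3-(dimethylaminomethyl)-2-oxoguaia-1(5),11(13)-dien-12,8-olide, via silyl dienol ether 18 (not isolated)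
Conditions: TMSOTf, iPr2NEt, CH2Cl2, 0 °C; then CH2=NMe2 I (Eschenmoser's salt), CH2Cl2, rt; aq. NaHCO3
Reagents that add atoms: N,N-dimethylmethyleneiminium iodide C=[N+](C)C.[I-]; trimethylsilyl triflate C[Si](C)(C)OS(=O)(=O)C(F)(F)F (silyl group of 18 only)
Why: Soft enolisation gives the cross-conjugated silyl dienol ether at the only enolisable α-carbon (C3) without a free enolate, and its Mannich reaction with the iminium salt installs a dimethylaminomethyl group as a masked methylene; the lactone methylene has no acidic hydrogen and the hindered base cannot add to it.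

Step 13
Reactants: 19 silyl-protected Mannich base
Product: 20 (4S,7R,8S,10S)-3-(dimethylaminomethyl)-4-hydroxy-2-oxoguaia-1(5),11(13)-dien-12,8-olide
Conditions: HF·pyridine, pyridine, THF, 0 °C → rt
Reagents that add atoms: none
Why: Fluoride cleaves the tertiary silyl ether under acidic, non-enolising conditions, so neither β-elimination nor retro-aldol cleavage of the β-hydroxy ketone should occur.

**Fragment 2**

Step 14
Reactants: 21 methyl 4-bromo-2-iodobenzoate
Product: 22 (4-bromo-2-iodophenyl)methanol
Conditions: DIBAL-H (2.5 equiv), CH2Cl2, −78 → 0 °C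
Reagents that add atoms: none
Why: DIBAL-H reduces the benzoate ester to the benzylic alcohol and leaves both aryl halides intact.

Step 15
Reactants: 22 benzylic alcohol
Product: 23 [(4-bromo-2-iodobenzyl)oxy](tert-butyl)diphenylsilane
Conditions: TBDPSCl, imidazole, DMF, rt
Reagents that add atoms: tert-butyldiphenylsilyl chloride CC(C)(C)[Si](Cl)(c1ccccc1)c1ccccc1
Why: Silylation gives a benzylic ether that withstands the Grignard, hydride, acid and silyl triflate steps and is removed last by fluoride.

Step 16
Reactants: 23 aryl iodide; 24 succinic anhydride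
Product: 26 4-[5-bromo-2-(tert-butyldiphenylsilyloxymethyl)phenyl]-4-oxobutanoic acid, via aryl Grignard reagent 25 (not isolated)
Conditions: iPrMgCl·LiCl, THF, −30 °C; then succinic anhydride, −78 → 0 °C; aq. HCl
Reagents that add atoms: isopropylmagnesium chloride–lithium chloride CC(C)[Mg]Cl.[Li+].[Cl-] (MgCl of 25 only)
Why: Iodine–magnesium exchange is selective for the iodide over the bromide, and the aryl Grignard reagent opens the anhydride to the keto acid, whose carboxylate protects the ketone from a second addition.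

Step 17
Reactants: 26 keto acid
Product: 27 4-[5-bromo-2-(tert-butyldiphenylsilyloxymethyl)phenyl]pent-4-enoic acid
Conditions: Ph3PCH3Br, KOtBu, THF, 0 °C → reflux; aq. HCl work-up
Reagents that add atoms: methyltriphenylphosphonium bromide C[P+](c1ccccc1)(c1ccccc1)c1ccccc1.[Br-]
Why: Wittig methylenation of the aryl ketone, with the acid carried as its potassium salt, gives the 1,1-disubstituted alkene.

Step 18
Reactants: 27 pentenoic acid
Product: 28 (R)-4-[5-bromo-2-(tert-butyldiphenylsilyloxymethyl)phenyl]pentanoic acid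
Conditions: H2 (6 atm), [Ir(cod)(SIPHOX)][B(3,5-(CF3)2C6H3)4] (1 mol%), Et3N (0.5 equiv), MeOH, rt
Reagents that add atoms: none
Why: Carboxy-directed iridium-catalysed asymmetric hydrogenation of the 4-aryl-4-pentenoic acid sets the benzylic methyl stereocentre by catalyst control, the bound carboxylate fixing the olefin face; the aryl bromide and the silyl ether should not be reduced.

Step 19
Reactants: 28 (R)-acid
Product: 29 (R)-4-[5-bromo-2-(tert-butyldiphenylsilyloxymethyl)phenyl]pentan-1-ol
Conditions: BH3·SMe2, THF, 0 °C → rt; MeOH quench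
Reagents that add atoms: none
Why: Borane reduces the carboxylic acid chemoselectively to the primary alcohol.

Step 20
Reactants: 29 primary alcohol
Product: 30 (R)-4-[5-bromo-2-(tert-butyldiphenylsilyloxymethyl)phenyl]pentyl acetate
Conditions: Ac2O, pyridine, DMAP (cat.), CH2Cl2, rt
Reagents that add atoms: acetic anhydride CC(=O)OC(C)=O
Why: Acetylation installs the primary acetate of the target, which also masks this hydroxyl during the later acylation.

Step 21
Reactants: 30 aryl bromide
Product: 31 tert-butyl 2-[3-[(R)-5-acetoxypentan-2-yl]-4-(tert-butyldiphenylsilyloxymethyl)phenyl]acetate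
Conditions: BrZnCH2CO2tBu (preformed), Pd2(dba)3 (2 mol%), XPhos (8 mol%), THF, 50 °C
Reagents that add atoms: (2-tert-butoxy-2-oxoethyl)zinc bromide CC(C)(C)OC(=O)C[Zn]Br
Why: Palladium-catalysed cross-coupling of the aryl bromide with the Reformatsky reagent (α-arylation of an acetate) introduces the acetic ester arm under neutral conditions that spare the acetate.

Step 22
Reactants: 31 tert-butyl ester
Product: 32 2-[3-[(R)-5-acetoxypentan-2-yl]-4-(tert-butyldiphenylsilyloxymethyl)phenyl]acetic acid
Conditions: CF3CO2H, CH2Cl2, 0 °C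
Reagents that add atoms: none
Why: Acidolysis cleaves the tert-butyl ester by loss of isobutene and should leave the acetate and the silyl ether in place.

**Union and end game**

Step 23
Reactants: 20 amino alcohol; 32 arylacetic acid
Product: 33 ester of the C4 hydroxyl of 20 with acid 32
Conditions: DCC, DMAP (0.3 equiv), CH2Cl2, 0 °C → rt
Reagents that add atoms: none
Why: Steglich esterification (carbodiimide activation, DMAP acyl transfer) acylates the tertiary alcohol under nearly neutral conditions and joins the fragments through the C4–O bond.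

Step 24
Reactants: 33 ester Mannich base
Product: 35 4-arylacetoxy-3-methylene-2-oxoguaia-1(5),11(13)-dien-12,8-olide, via ammonium iodide 34 (not isolated)
Conditions: MeI, MeCN, rt; then aq. NaHCO3, CH2Cl2, rt
Reagents that add atoms: iodomethane CI (N-methyl group of 34 only)
Why: Quaternisation and mild base-induced β-elimination of trimethylamine from the Mannich base unveil the methylene on C3; trimethylamine leaves far more readily than the C4 carboxylate, so the ester should stay.

Step 25
Reactants: 35 methylene dienone ester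
Product: 38 cis-fused δ-lactone C2 ketone, via ketene silyl acetal 36 (not isolated), via silyl dienol ether 37 (not isolated)
Conditions: TMSOTf (3 equiv), iPr2NEt (4 equiv), CH2Cl2 (0.005 M), −78 → −30 °C; then 1 M HCl, THF, 0 °C
Reagents that add atoms: trimethylsilyl triflate C[Si](C)(C)OS(=O)(=O)C(F)(F)F (silyl groups of 36 and 37 only)
Why: Silyl triflate and the hindered amine convert the benzylic arylacetate, the most acidic C–H, into ketene silyl acetal 36, whose carbon C11′ adds to the terminal carbon C13′ of the silyl triflate-activated cross-conjugated dienone to give 2-silyloxycyclopentadiene 37, which is hydrolysed with C-protonation at C3. The closest known reaction type is the one-pot soft-enolisation Mukaiyama–Michael addition of ketene silyl acetals to enones, here in its intramolecular, lactone-forming form. The δ-lactone closes in a 6-endo-trig (enolendo) mode, possible because C13′ is the β-carbon of the C2 carbonyl and lies six atoms from C11′ through the C4–O–C12′ ester. C3 is set by protonation on the face opposite the new ring, which gives the cis-fused bicycle (also the thermodynamic outcome), while C11′ is an epimerisable α-aryl lactone centre whose pseudo-equatorial aryl epimer, with the aryl group cis to the C3–C2 bond, is the target configuration and is secured by equilibration in step 27. The step needs 1,4- over 1,2-addition and ring closure over intermolecular addition to the lactone methylene, secured by the soft silyl nucleophile, the higher electrophilicity of the dienone and high dilution; it must also avoid β-elimination of the C4 carboxylate, secured because the C3 enol is carried as its silyl ether and no free enolate forms.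

Step 26
Reactants: 38 ketone
Product: 39 C2 alcohol (hydroxyl cis to C13′ and to the C4 oxygen)
Conditions: NaBH4, CeCl3·7H2O, MeOH–THF, −78 °C; AcOH quench
Reagents that add atoms: none
Why: Luche 1,2-reduction should deliver hydride to C2 on the face anti to the adjacent C13′ substituent, the lactone ring and the pseudoaxial C10 methyl, giving the alcohol cis to the lactone CH2 as in the target; low temperature and an acidic quench guard against β-elimination and acyl migration.

Step 27
Reactants: 39 alcohol
Product: 40 target with the benzylic hydroxyl as its tert-butyldiphenylsilyl ether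
Conditions: Ac2O, pyridine, DMAP (cat.), CH2Cl2, 0 °C; then DBU (0.1 equiv), toluene, 0 °C → rt
Reagents that add atoms: acetic anhydride CC(=O)OC(C)=O
Why: Acetylation of the allylic alcohol directly after reduction forestalls 1,3-acyl migration of the lactone to the C2 oxygen, and brief treatment with catalytic DBU equilibrates the α-aryl lactone centre C11′ to the pseudo-equatorial epimer, expected to be the more stable one.

Step 28
Reactants: 40 silyl ether
Product: 41 CNP0205574.1
Conditions: HF·pyridine, pyridine, THF, 0 °C → rt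
Reagents that add atoms: none
Why: Buffered HF·pyridine removes the benzylic silyl ether without affecting the acetates, the two lactones or the exocyclic methylene.

**Compound list**

1 | (S)-linalool | C=C[C@@](C)(O)CCC=C(C)C | starting material
2 | (S)-1-methylcyclopent-2-en-1-ol | C1=C[C@@](C)(O)CC1 | intermediate
3 | (S)-tert-butyldimethyl[(1-methylcyclopent-2-en-1-yl)oxy]silane | C1=C[C@@](C)(O[Si](C)(C)C(C)(C)C)CC1 | intermediate
4 | (S)-4-(tert-butyldimethylsilyloxy)-4-methylcyclopent-2-en-1-one | O=C1C=C[C@@](C)(O[Si](C)(C)C(C)(C)C)C1 | intermediate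
5 | (3S,4S)-4-(tert-butyldimethylsilyloxy)-4-methyl-3-(pinacolboryl)cyclopentan-1-one (drawn epimer) | O=C1C[C@H](B2OC(C)(C)C(C)(C)O2)[C@@](C)(O[Si](C)(C)C(C)(C)C)C1 | intermediate (not isolated)
6 | (3S,4S)-4-(tert-butyldimethylsilyloxy)-3-hydroxy-4-methylcyclopentan-1-one (hydroxyl drawn trans to the silyloxy group; centre lost in step 5) | O=C1C[C@H](O)[C@@](C)(O[Si](C)(C)C(C)(C)C)C1 | intermediate
7 | (S)-4-(tert-butyldimethylsilyloxy)-4-methylcyclopentane-1,3-dione | O=C1CC(=O)[C@@](C)(O[Si](C)(C)C(C)(C)C)C1 | intermediate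
8 | (E)-but-2-enal | C/C=C/C=O | starting material
9 | (4S,6S)-6-(tert-butyldimethylsilyloxy)-2-hydroxy-4,6-dimethyl-3,4,6,7-tetrahydrocyclopenta[b]pyran-5(2H)-one (both anomers) | O=C1C2=C(OC(O)C[C@@H]2C)C[C@]1(C)O[Si](C)(C)C(C)(C)C | intermediate (not isolated)
10 | (4S,6S)-6-(tert-butyldimethylsilyloxy)-2-methoxy-4,6-dimethyl-3,4,6,7-tetrahydrocyclopenta[b]pyran-5(2H)-one (both anomers) | O=C1C2=C(OC(OC)C[C@@H]2C)C[C@]1(C)O[Si](C)(C)C(C)(C)C | intermediate
11 | (4S,6S)-5-allyl-6-(tert-butyldimethylsilyloxy)-2-methoxy-4,6-dimethyl-2,3,4,5,6,7-hexahydrocyclopenta[b]pyran-5-ol (epimers at C2 and C5) | C=CCC1(O)C2=C(OC(OC)C[C@@H]2C)C[C@]1(C)O[Si](C)(C)C(C)(C)C | intermediate (not isolated)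
12 | (S)-3-[(S)-2-allyl-3-(tert-butyldimethylsilyloxy)-3-methyl-5-oxocyclopent-1-en-1-yl]butanal | O=CC[C@H](C)C1=C(CC=C)[C@@](C)(O[Si](C)(C)C(C)(C)C)CC1=O | intermediate
13 | (S)-3-[(S)-3-(tert-butyldimethylsilyloxy)-3-methyl-2-(3-methylbut-2-en-1-yl)-5-oxocyclopent-1-en-1-yl]butanal | O=CC[C@H](C)C1=C(CC=C(C)C)[C@@](C)(O[Si](C)(C)C(C)(C)C)CC1=O | intermediate
14 | (3S,5R,6S,8S)-3-(tert-butyldimethylsilyloxy)-6-hydroxy-3,8-dimethyl-5-(prop-1-en-2-yl)-3,4,5,6,7,8-hexahydroazulen-1(2H)-one | C=C(C)[C@H]1CC2=C(C(=O)C[C@]2(C)O[Si](C)(C)C(C)(C)C)[C@@H](C)C[C@@H]1O | intermediate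
15 | (3S,5R,6S,8S)-3-(tert-butyldimethylsilyloxy)-6-hydroxy-5-(3-hydroxyprop-1-en-2-yl)-3,8-dimethyl-3,4,5,6,7,8-hexahydroazulen-1(2H)-one | C=C(CO)[C@H]1CC2=C(C(=O)C[C@]2(C)O[Si](C)(C)C(C)(C)C)[C@@H](C)C[C@@H]1O | intermediate
16 | (4S,7R,8S,10S)-4-(tert-butyldimethylsilyloxy)-12-hydroxy-8,12-epoxyguaia-1(5),11(13)-dien-2-one (lactol, both C12 epimers) | C=C1C(O)O[C@H]2C[C@H](C)C3=C(C[C@H]12)[C@@](C)(O[Si](C)(C)C(C)(C)C)CC3=O | intermediate (not isolated)
17 | (4S,7R,8S,10S)-4-(tert-butyldimethylsilyloxy)-2-oxoguaia-1(5),11(13)-dien-12,8-olide (trans-fused γ-lactone) | C=C1C(=O)O[C@H]2C[C@H](C)C3=C(C[C@H]12)[C@@](C)(O[Si](C)(C)C(C)(C)C)CC3=O | intermediate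
18 | C2 trimethylsilyl dienol ether of 17 (C2=C3 and C1=C5 double bonds) | C=C1C(=O)O[C@H]2C[C@H](C)C3=C(C[C@H]12)[C@@](C)(O[Si](C)(C)C(C)(C)C)C=C3O[Si](C)(C)C | intermediate (not isolated)
19 | (4S,7R,8S,10S)-4-(tert-butyldimethylsilyloxy)-3-(dimethylaminomethyl)-2-oxoguaia-1(5),11(13)-dien-12,8-olide (C3 epimers) | C=C1C(=O)O[C@H]2C[C@H](C)C3=C(C[C@H]12)[C@@](C)(O[Si](C)(C)C(C)(C)C)C(CN(C)C)C3=O | intermediate
20 | (4S,7R,8S,10S)-3-(dimethylaminomethyl)-4-hydroxy-2-oxoguaia-1(5),11(13)-dien-12,8-olide (C3 epimers) | C=C1C(=O)O[C@H]2C[C@H](C)C3=C(C[C@H]12)[C@@](C)(O)C(CN(C)C)C3=O | intermediate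
21 | methyl 4-bromo-2-iodobenzoate | COC(=O)c1ccc(Br)cc1I | starting material
22 | (4-bromo-2-iodophenyl)methanol | OCc1ccc(Br)cc1I | intermediate
23 | [(4-bromo-2-iodobenzyl)oxy](tert-butyl)diphenylsilane | CC(C)(C)[Si](OCc1ccc(Br)cc1I)(c1ccccc1)c1ccccc1 | intermediate
24 | succinic anhydride | O=C1CCC(=O)O1 | starting material
25 | [5-bromo-2-(tert-butyldiphenylsilyloxymethyl)phenyl]magnesium chloride | Cl[Mg]c1cc(Br)ccc1CO[Si](c1ccccc1)(c1ccccc1)C(C)(C)C | intermediate (not isolated)
26 | 4-[5-bromo-2-(tert-butyldiphenylsilyloxymethyl)phenyl]-4-oxobutanoic acid | OC(=O)CCC(=O)c1cc(Br)ccc1CO[Si](c1ccccc1)(c1ccccc1)C(C)(C)C | intermediate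
27 | 4-[5-bromo-2-(tert-butyldiphenylsilyloxymethyl)phenyl]pent-4-enoic acid | C=C(CCC(=O)O)c1cc(Br)ccc1CO[Si](c1ccccc1)(c1ccccc1)C(C)(C)C | intermediate
28 | (R)-4-[5-bromo-2-(tert-butyldiphenylsilyloxymethyl)phenyl]pentanoic acid | C[C@H](CCC(=O)O)c1cc(Br)ccc1CO[Si](c1ccccc1)(c1ccccc1)C(C)(C)C | intermediate
29 | (R)-4-[5-bromo-2-(tert-butyldiphenylsilyloxymethyl)phenyl]pentan-1-ol | C[C@H](CCCO)c1cc(Br)ccc1CO[Si](c1ccccc1)(c1ccccc1)C(C)(C)C | intermediate
30 | (R)-4-[5-bromo-2-(tert-butyldiphenylsilyloxymethyl)phenyl]pentyl acetate | C[C@H](CCCOC(C)=O)c1cc(Br)ccc1CO[Si](c1ccccc1)(c1ccccc1)C(C)(C)C | intermediate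
31 | tert-butyl 2-[3-[(R)-5-acetoxypentan-2-yl]-4-(tert-butyldiphenylsilyloxymethyl)phenyl]acetate | C[C@H](CCCOC(C)=O)c1cc(CC(=O)OC(C)(C)C)ccc1CO[Si](c1ccccc1)(c1ccccc1)C(C)(C)C | intermediate
32 | 2-[3-[(R)-5-acetoxypentan-2-yl]-4-(tert-butyldiphenylsilyloxymethyl)phenyl]acetic acid | C[C@H](CCCOC(C)=O)c1cc(CC(=O)O)ccc1CO[Si](c1ccccc1)(c1ccccc1)C(C)(C)C | intermediate
33 | ester of the C4 hydroxyl of 20 with acid 32 (C3 epimers; other centres as in 20 and 32) | C=C1C(=O)O[C@H]2C[C@H](C)C3=C(C[C@H]12)[C@@](C)(OC(=O)Cc4ccc(CO[Si](c5ccccc5)(c5ccccc5)C(C)(C)C)c([C@H](C)CCCOC(C)=O)c4)C(CN(C)C)C3=O | intermediate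
34 | N-methyl ammonium iodide of 33 | C=C1C(=O)O[C@H]2C[C@H](C)C3=C(C[C@H]12)[C@@](C)(OC(=O)Cc4ccc(CO[Si](c5ccccc5)(c5ccccc5)C(C)(C)C)c([C@H](C)CCCOC(C)=O)c4)C(C[N+](C)(C)C)C3=O.[I-] | intermediate (not isolated)
35 | 4-arylacetoxy-3-methylene-2-oxoguaia-1(5),11(13)-dien-12,8-olide (aryl group as in 32; C4, C7, C8, C10 arranged as in 41) | C=C1C(=O)O[C@H]2C[C@H](C)C3=C(C[C@H]12)[C@@](C)(OC(=O)Cc4ccc(CO[Si](c5ccccc5)(c5ccccc5)C(C)(C)C)c([C@H](C)CCCOC(C)=O)c4)C(=C)C3=O | intermediate
36 | ketene trimethylsilyl acetal of the arylacetate of 35 (either double-bond geometry) | C=C1C(=O)O[C@H]2C[C@H](C)C3=C(C[C@H]12)[C@@](C)(OC(O[Si](C)(C)C)=Cc4ccc(CO[Si](c5ccccc5)(c5ccccc5)C(C)(C)C)c([C@H](C)CCCOC(C)=O)c4)C(=C)C3=O | intermediate (not isolated)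
37 | cyclised 2-trimethylsilyloxy cyclopentadiene with the δ-lactone closed (C11′ drawn as in 41) | C=C1C(=O)O[C@H]2C[C@H](C)C3=C(C[C@H]12)[C@@]1(C)OC(=O)[C@@H](c2ccc(CO[Si](c4ccccc4)(c4ccccc4)C(C)(C)C)c([C@H](C)CCCOC(C)=O)c2)CC1=C3O[Si](C)(C)C | intermediate (not isolated)
38 | C2 ketone with the δ-lactone cis-fused at C3/C4 and the aryl group on C11′ cis to the C3–C2 bond; benzylic hydroxyl as silyl ether; other centres as in 41 | C=C1C(=O)O[C@H]2C[C@H](C)C3=C(C[C@H]12)[C@@]1(C)OC(=O)[C@@H](c2ccc(CO[Si](c4ccccc4)(c4ccccc4)C(C)(C)C)c([C@H](C)CCCOC(C)=O)c2)C[C@H]1C3=O | intermediate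
39 | C2 alcohol of 38 (hydroxyl cis to C13′ and to the C4 oxygen) | C=C1C(=O)O[C@H]2C[C@H](C)C3=C(C[C@H]12)[C@@]1(C)OC(=O)[C@@H](c2ccc(CO[Si](c4ccccc4)(c4ccccc4)C(C)(C)C)c([C@H](C)CCCOC(C)=O)c2)C[C@H]1[C@H]3O | intermediate
40 | tert-butyldiphenylsilyl ether of the target at the benzylic hydroxyl | C=C1C(=O)O[C@H]2C[C@H](C)C3=C(C[C@H]12)[C@@]1(C)OC(=O)[C@@H](c2ccc(CO[Si](c4ccccc4)(c4ccccc4)C(C)(C)C)c([C@H](C)CCCOC(C)=O)c2)C[C@H]1[C@H]3OC(C)=O | intermediate
41 | CNP0205574.1 | C=C1C(=O)O[C@H]2C[C@H](C)C3=C(C[C@H]12)[C@@]1(C)OC(=O)[C@@H](c2ccc(CO)c([C@H](C)CCCOC(C)=O)c2)C[C@H]1[C@H]3OC(C)=O | target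

**Step count and risks**

Total step count: 28. Longest linear sequence: 19 steps (steps 1–13 and 23–28); fragment 2 takes 9 steps (14–22).

Steps most likely to fail:

1. Step 25. The closure may be diverted by competing γ-silylation of the dienone, by oligomerisation at the C3 methylene, or by loss of the C4 carboxylate during hydrolysis of the silyl dienol ether. Fallback: the C11′–C13′ bond is made by a tin hydride radical cyclisation instead. Acid 32 is converted (SOCl2, then NBS with catalytic HBr) into the α-bromo acid chloride F1, which acylates amino alcohol 20 (pyridine, CH2Cl2, −20 °C) to give the bromo ester F2. Methylation with MeI gives the ammonium iodide F3, and aqueous NaHCO3 gives the bromo dienone F4. Bu3SnH and Et3B/air in toluene (−78 → 0 °C, high dilution) then generate the benzylic α-ester radical, which closes in a 6-endo mode on C13′; hydrogen-atom transfer to the resulting α-keto radical gives ketone 38, where the route is rejoined.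

2. Step 9. The seven-membered ene closure may be slow, may be diverted to chloride-trapped Prins products, or may show poor facial control relative to C10. Fallback: the same bond is formed by an intramolecular Nozaki–Hiyama–Kishi-type allylation. Prenyl aldehyde 13 is oxidised at the (E)-methyl group (SeO2, tBuOOH) to the allylic alcohol F5, which is converted under Corey–Kim conditions (NBS, Me2S) into the allylic bromide F6. CrCl2 (divalent chromium) in THF at high dilution then gives an allylchromium species that adds to the aldehyde through a chair transition state with anti selectivity and delivers homoallylic alcohol 14, where the route is rejoined.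

3. Step 23. Acyl transfer to the hindered tertiary alcohol may stall, the activated acid may be lost to N-acylurea formation, or the β-amino ketone may eliminate under the coupling conditions. Fallback: the order is changed so that the less hindered alcohol is esterified before C3 is substituted. Lactone 17 is desilylated (HF·pyridine) to the hydroxy enone F7, which is esterified with acid 32 (DCC, DMAP) to the keto ester F8. Acid-mediated α-methylenation of the ketone (paraformaldehyde, N-methylanilinium trifluoroacetate, THF, 65 °C) proceeds through the enol, should leave the arylacetate untouched, and gives dienone 35 directly, where the route is rejoined.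

Further compounds
F1 | step 25 | 2-bromo-2-[3-[(R)-5-acetoxypentan-2-yl]-4-(tert-butyldiphenylsilyloxymethyl)phenyl]acetyl chloride (both epimers at the bromo carbon) | C[C@H](CCCOC(C)=O)c1cc(C(Br)C(Cl)=O)ccc1CO[Si](c1ccccc1)(c1ccccc1)C(C)(C)C
F2 | step 25 | ester of the C4 hydroxyl of 20 with the α-bromo acid of F1 | C=C1C(=O)O[C@H]2C[C@H](C)C3=C(C[C@H]12)[C@@](C)(OC(=O)C(Br)c4ccc(CO[Si](c5ccccc5)(c5ccccc5)C(C)(C)C)c([C@H](C)CCCOC(C)=O)c4)C(CN(C)C)C3=O
F3 | step 25 | N-methyl ammonium iodide of F2 | C=C1C(=O)O[C@H]2C[C@H](C)C3=C(C[C@H]12)[C@@](C)(OC(=O)C(Br)c4ccc(CO[Si](c5ccccc5)(c5ccccc5)C(C)(C)C)c([C@H](C)CCCOC(C)=O)c4)C(C[N+](C)(C)C)C3=O.[I-]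
F4 | step 25 | α-bromo analogue of dienone 35 | C=C1C(=O)O[C@H]2C[C@H](C)C3=C(C[C@H]12)[C@@](C)(OC(=O)C(Br)c4ccc(CO[Si](c5ccccc5)(c5ccccc5)C(C)(C)C)c([C@H](C)CCCOC(C)=O)c4)C(=C)C3=O
F5 | step 9 | (S)-3-[(S)-3-(tert-butyldimethylsilyloxy)-2-[(E)-4-hydroxy-3-methylbut-2-en-1-yl]-3-methyl-5-oxocyclopent-1-en-1-yl]butanal | O=CC[C@H](C)C1=C(C/C=C(\C)CO)[C@@](C)(O[Si](C)(C)C(C)(C)C)CC1=O
F6 | step 9 | (S)-3-[(S)-2-[(E)-4-bromo-3-methylbut-2-en-1-yl]-3-(tert-butyldimethylsilyloxy)-3-methyl-5-oxocyclopent-1-en-1-yl]butanal | O=CC[C@H](C)C1=C(C/C=C(\C)CBr)[C@@](C)(O[Si](C)(C)C(C)(C)C)CC1=O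
F7 | step 23 | (4S,7R,8S,10S)-4-hydroxy-2-oxoguaia-1(5),11(13)-dien-12,8-olide | C=C1C(=O)O[C@H]2C[C@H](C)C3=C(C[C@H]12)[C@@](C)(O)CC3=O
F8 | step 23 | ester of the C4 hydroxyl of F7 with acid 32 | C=C1C(=O)O[C@H]2C[C@H](C)C3=C(C[C@H]12)[C@@](C)(OC(=O)Cc4ccc(CO[Si](c5ccccc5)(c5ccccc5)C(C)(C)C)c([C@H](C)CCCOC(C)=O)c4)CC3=O
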